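**Plan**

Gibberellane numbering is used: ring A C1–C5 and C10, ring B C5, C6, C8, C9, C10, ring C C8, C9, C11–C14, ring D C8, C14, C13, C16, C15; C7 is the acid on C6, C19 the lactone carbonyl, C17 the methylene on C16.
Feature: the bridgehead tertiary carbinol C13 next to the exocyclic C16=C17 methylene of ring D is the retron of a C13 ketyl adding to a terminal alkyne on a propargyl arm at quaternary C8.
Retrosynthesis cuts C13–C16 (ring D) first, then the C12–O bond (α-oxygenation of the freed C13 ketone) and the C16≡C17 bond (aldehyde homologation), which leads back to gibberellic acid (1) with ring D cleaved.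
Forward: rings A, B, C and the 19,10-lactone are carried intact from 1; ring D is opened (C16=C17 ozonolysis, C13–C16 glycol cleavage), C17 is put back as the alkyne terminus, C12 is oxygenated, and ring D is closed last.
Stereochemistry: C3, C4, C5, C6, C8, C9 and C10 come from 1; C12 from convex-face enolate hydroxylation followed by Mitsunobu inversion; C13 from the geometry of the bridged 5-exo closure.

Key step: step 11

Assumption: gibberellic acid, the bulk fermentation product that already holds rings A–C, the lactone and seven of the nine stereocenters, is taken as the commercial starting material. The route is therefore a relay (partial) synthesis in which only ring D is taken apart and rebuilt; the target is the (12S)-12-hydroxy derivative of 1.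

**Step 1**
Reactants: 1 gibberellic acid
Product: 2 gibberellic acid SEM ester (C7 [2-(trimethylsilyl)ethoxy]methyl ester)
Conditions: SEMCl, i-Pr2NEt, DMF, 0 °C
Reagents that add atoms: 2-(trimethylsilyl)ethoxymethyl chloride, C[Si](C)(C)CCOCCl
Why: Carboxylate O-alkylation (acetal ester formation): only the C7 acid is ionised by the amine base, so the chloromethyl ether alkylates it in preference to the two hydroxyl groups, and the SEM ester should survive the later basic and reductive steps yet fall to fluoride at the end; no stereocenter is involved.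

**Step 2**
Reactants: 2 gibberellic acid SEM ester
Product: 3 3-O-TBS gibberellic acid SEM ester
Conditions: TBSCl, imidazole, DMF, 40 °C
Reagents that add atoms: tert-butyldimethylsilyl chloride, CC(C)(C)[Si](C)(C)Cl
Why: Silyl ether formation with TBSCl/imidazole: the secondary allylic 3-hydroxyl is silylated while the tertiary bridgehead 13-hydroxyl does not react, which blocks retro-aldol opening of ring A and lactone migration in the basic steps that follow.

**Step 3**
Reactants: 3 3-O-TBS gibberellic acid SEM ester
Product: 5 3-O-TBS-13-hydroxy-17-nor-16-oxo ketol SEM ester (16-norketone), via ozonide 4 (not isolated)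
Conditions: O3, CH2Cl2, −78 °C, Sudan Red 7B end point; then Me2S, −78 °C to rt
Reagents that add atoms: ozone, [O-][O+]=O
Why: Ozonolysis with reductive work-up: the electron-rich 1,1-disubstituted C16=C17 alkene is attacked much faster than the C1=C2 alkene, which is deactivated by the allylic lactone and silyloxy oxygens and shielded by C10, and the dye end point stops the ozone at one equivalent.

**Step 4**
Reactants: 5 16-norketone
Product: 6 3-O-TBS-17-nor-13,16-diol SEM ester (both C16 epimers)
Conditions: NaBH4, MeOH/THF, 0 °C
Reagents that add atoms: none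
Why: Borohydride reduction: the strained cyclopentanone is reduced at 0 °C while the hindered lactone and the acetal ester are left alone, and the configuration of the new C16 carbinol is irrelevant because C16 becomes an aldehyde carbon in the next step.

**Step 5**
Reactants: 6 17-nor-13,16-diol
Product: 7 ring D seco keto aldehyde (ring C is a cyclohexanone with C13=O; C8 carries the C15–C16 arm CH2–CHO; 3-O-TBS; SEM ester)
Conditions: Pb(OAc)4, CH2Cl2, 0 °C
Reagents that add atoms: none
Why: Criegee glycol cleavage: Pb(OAc)4 cleaves the cis-diol through the cyclic lead diester and the trans-diol, more slowly, through the open pathway, so both C16 epimers should open ring D between C13 and C16 to the C13 ketone and the C16 aldehyde without touching the quaternary C8.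

**Step 6**
Reactants: 7 ring D seco keto aldehyde
Product: 8 ring D seco ynone (13-oxo, 8-propargyl; 3-O-TBS; SEM ester)
Conditions: dimethyl (1-diazo-2-oxopropyl)phosphonate, K2CO3, MeOH, 0 °C to rt
Reagents that add atoms: dimethyl (1-diazo-2-oxopropyl)phosphonate, COP(=O)(OC)C(=[N+]=[N-])C(C)=O
Why: Seyferth–Gilbert homologation in the Ohira–Bestmann form: the diazomethylphosphonate anion made in the flask condenses with the aldehyde far faster than with the hindered ketone, and the competing C12-to-C16 aldol is reversible and cannot dehydrate (a bridgehead alkene would result), whereas loss of nitrogen to the terminal alkyne is irreversible; C17 is thereby returned.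

**Step 7**
Reactants: 8 ring D seco ynone
Product: 10 (12R)-12-hydroxy seco ynone (12-epimer; hydroxyl cis to H-9 and to the propargyl arm), via potassium enolate 9 (not isolated)
Conditions: KN(SiMe3)2, THF, −78 °C; then 2-(phenylsulfonyl)-3-phenyloxaziridine, −78 °C; AcOH quench
Reagents that add atoms: 2-(phenylsulfonyl)-3-phenyloxaziridine, O=S(=O)(c1ccccc1)N1OC1c1ccccc1
Why: Davis enolate hydroxylation: the bulky amide should remove a proton from the C12 methylene and not from the neopentyl C14 methylene (nor from the alkyne, which is the weaker acid), and the oxaziridine should deliver oxygen to the convex face of the cis-fused B/C bicycle, anti to the C9–C10 bond, which sets C12 as R, the epimer of the target.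

**Step 8**
Reactants: 10 (12R)-12-hydroxy seco ynone
Product: 11 (12S)-12-formyloxy seco ynone (oxygen cis to C10, trans to the propargyl arm)
Conditions: HCO2H, PPh3, DIAD, THF, 0 °C to rt
Reagents that add atoms: formic acid, O=CO
Why: Mitsunobu inversion: formate displaces the oxyphosphonium group in a bimolecular substitution at the carbon next to the carbonyl, which is activated toward displacement, so C12 is inverted to the S configuration of the target.

**Step 9**
Reactants: 11 (12S)-12-formyloxy seco ynone
Product: 12 (12S)-12-hydroxy seco ynone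
Conditions: KHCO3 (cat.), MeOH, 0 °C
Reagents that add atoms: none
Why: Base-catalysed transesterification: a formate is methanolysed under bicarbonate far faster than the hindered C7 acetal ester or the lactone, and bicarbonate at 0 °C should not enolise the ketol, so C12 keeps its configuration.

**Step 10**
Reactants: 12 (12S)-12-hydroxy seco ynone
Product: 13 (12S)-3,12-bis-O-TBS ring D seco ynone SEM ester (13-oxo, 8-propargyl)
Conditions: TBSOTf, 2,6-lutidine, CH2Cl2, −78 °C
Reagents that add atoms: tert-butyldimethylsilyl trifluoromethanesulfonate, CC(C)(C)[Si](C)(C)OS(=O)(=O)C(F)(F)F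
Why: Silylation with a silyl triflate: TBSOTf/2,6-lutidine silylates the hindered secondary hydroxyl at −78 °C without enolising the ketone and turns the C12 oxygen into a poor leaving group for the reductive step.

**Step 11**
Reactants: 13 (12S)-3,12-bis-O-TBS ring D seco ynone SEM ester
Product: 14 (12S)-12-hydroxygibberellic acid 3,12-bis-TBS ether SEM ester
Conditions: SmI2 (2.5 equiv), HMPA, t-BuOH, THF, −78 to −30 °C; aq NH4Cl
Reagents that add atoms: none
Why: SmI2 activated by HMPA transfers one electron to the C13 ketone, the only carbonyl it can reduce here (lactone and acetal ester are inert), and the samarium ketyl adds to the internal alkyne carbon C16; the C17 vinyl radical is then reduced by a second SmI2 and protonated by tert-butanol, leaving the exocyclic methylene. The closest known reaction type is the reductive ketyl–alkyne cyclisation of acetylenic ketones to 2-methylenecyclopentanols, which is documented for bridgehead carbinols of bicyclo[3.2.1]octanes. Ring D (C8, C14, C13, C16, C15) closes in the 5-exo-dig mode through the new C13–C16 bond and completes the bicyclo[3.2.1]octane. The new C13 stereocenter is controlled by the tether alone: the propargyl arm is axial on C8 and 1,3 to C13 across C14, so C16 can reach only one face of the ketyl and the hydroxyl is forced into the equatorial position. The selectivity needed is ring closure ahead of reductive loss of the C12 silyloxy group, and it should be secured by the poor silanolate leaving group, the low temperature and the enforced proximity of the alkyne.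

**Step 12**
Reactants: 14 (12S)-12-hydroxygibberellic acid 3,12-bis-TBS ether SEM ester
Product: 15 (12S)-12-hydroxygibberellic acid (the target gibberellin)
Conditions: 48% aq HF, MeCN, 0 °C to rt
Reagents that add atoms: none
Why: Fluoride-mediated global deprotection: HF cleaves both silyl ethers and attacks the silicon of the SEM group, which fragments to fluorotrimethylsilane, ethene and formaldehyde and frees the C7 acid, at an acidity that the allylic lactone and the tertiary allylic carbinol should tolerate; no stereocenter is affected.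

**Compound list**

1 | gibberellic acid | C=C1C[C@]23C[C@@]1(O)CC[C@H]2[C@@]12C=C[C@H](O)[C@@](C)(C(=O)O1)[C@H]2[C@@H]3C(=O)O | starting material
2 | gibberellic acid SEM ester | C=C1C[C@]23C[C@@]1(O)CC[C@H]2[C@@]12C=C[C@H](O)[C@@](C)(C(=O)O1)[C@H]2[C@@H]3C(=O)OCOCC[Si](C)(C)C | intermediate
3 | 3-O-TBS gibberellic acid SEM ester | C=C1C[C@]23C[C@@]1(O)CC[C@H]2[C@@]12C=C[C@H](O[Si](C)(C)C(C)(C)C)[C@@](C)(C(=O)O1)[C@H]2[C@@H]3C(=O)OCOCC[Si](C)(C)C | intermediate
4 | 16,17-ozonide of 3 (spiro-1,2,4-trioxolane at C16, C16 epimers) | C1OOC4(O1)C[C@]23C[C@@]4(O)CC[C@H]2[C@@]12C=C[C@H](O[Si](C)(C)C(C)(C)C)[C@@](C)(C(=O)O1)[C@H]2[C@@H]3C(=O)OCOCC[Si](C)(C)C | intermediate (not isolated)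
5 | 3-O-TBS-13-hydroxy-17-nor-16-oxo ketol SEM ester (16-norketone) | O=C1C[C@]23C[C@@]1(O)CC[C@H]2[C@@]12C=C[C@H](O[Si](C)(C)C(C)(C)C)[C@@](C)(C(=O)O1)[C@H]2[C@@H]3C(=O)OCOCC[Si](C)(C)C | intermediate
6 | 3-O-TBS-17-nor-13,16-diol SEM ester (both C16 epimers) | OC1C[C@]23C[C@@]1(O)CC[C@H]2[C@@]12C=C[C@H](O[Si](C)(C)C(C)(C)C)[C@@](C)(C(=O)O1)[C@H]2[C@@H]3C(=O)OCOCC[Si](C)(C)C | intermediate
7 | ring D seco keto aldehyde (13-oxo; C8–CH2–CHO) | O=CC[C@]23CC(=O)CC[C@H]2[C@@]12C=C[C@H](O[Si](C)(C)C(C)(C)C)[C@@](C)(C(=O)O1)[C@H]2[C@@H]3C(=O)OCOCC[Si](C)(C)C | intermediate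
8 | ring D seco ynone (13-oxo, 8-propargyl) | C#CC[C@]23CC(=O)CC[C@H]2[C@@]12C=C[C@H](O[Si](C)(C)C(C)(C)C)[C@@](C)(C(=O)O1)[C@H]2[C@@H]3C(=O)OCOCC[Si](C)(C)C | intermediate
9 | potassium C12=C13 enolate of 8 | [K+].C#CC[C@]23CC([O-])=CC[C@H]2[C@@]12C=C[C@H](O[Si](C)(C)C(C)(C)C)[C@@](C)(C(=O)O1)[C@H]2[C@@H]3C(=O)OCOCC[Si](C)(C)C | intermediate (not isolated)
10 | (12R)-12-hydroxy seco ynone (12-epimer) | C#CC[C@]23CC(=O)[C@H](O)C[C@H]2[C@@]12C=C[C@H](O[Si](C)(C)C(C)(C)C)[C@@](C)(C(=O)O1)[C@H]2[C@@H]3C(=O)OCOCC[Si](C)(C)C | intermediate
11 | (12S)-12-formyloxy seco ynone | C#CC[C@]23CC(=O)[C@@H](OC=O)C[C@H]2[C@@]12C=C[C@H](O[Si](C)(C)C(C)(C)C)[C@@](C)(C(=O)O1)[C@H]2[C@@H]3C(=O)OCOCC[Si](C)(C)C | intermediate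
12 | (12S)-12-hydroxy seco ynone | C#CC[C@]23CC(=O)[C@@H](O)C[C@H]2[C@@]12C=C[C@H](O[Si](C)(C)C(C)(C)C)[C@@](C)(C(=O)O1)[C@H]2[C@@H]3C(=O)OCOCC[Si](C)(C)C | intermediate
13 | (12S)-3,12-bis-O-TBS ring D seco ynone SEM ester (cyclisation precursor) | C#CC[C@]23CC(=O)[C@@H](O[Si](C)(C)C(C)(C)C)C[C@H]2[C@@]12C=C[C@H](O[Si](C)(C)C(C)(C)C)[C@@](C)(C(=O)O1)[C@H]2[C@@H]3C(=O)OCOCC[Si](C)(C)C | intermediate
14 | (12S)-12-hydroxygibberellic acid 3,12-bis-TBS ether SEM ester | C=C1C[C@]23C[C@@]1(O)[C@@H](O[Si](C)(C)C(C)(C)C)C[C@H]2[C@@]12C=C[C@H](O[Si](C)(C)C(C)(C)C)[C@@](C)(C(=O)O1)[C@H]2[C@@H]3C(=O)OCOCC[Si](C)(C)C | intermediate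
15 | (12S)-12-hydroxygibberellic acid (the target gibberellin) | C=C1C[C@]23C[C@@]1(O)[C@@H](O)C[C@H]2[C@@]12C=C[C@H](O)[C@@](C)(C(=O)O1)[C@H]2[C@@H]3C(=O)O | target

**Step count and risks**

Total step count: 12. Longest linear sequence: 12 steps (1 to 15).

Most likely to fail, step 11: in the chair of ring C that holds the propargyl arm over C13, the C12–O bond is axial and overlaps with the ketyl, so a second electron transfer with loss of silanolate (deoxygenation at C12), or plain reduction of the ketone, may outrun the C13–C16 bond formation. The fallback sets out from 13 and comes back at 14. Iodoboration of the terminal alkyne with B-iodo-9-borabicyclo[3.3.1]nonane (pentane/CH2Cl2, −20 °C) should give the (Z)-2-iodoalkenylborane F1. Acetic acid then protonolyses the C–B bond in the same flask to the 2-iodoallyl ketone F2. CrCl2 with catalytic NiCl2 in DMSO should close ring D by intramolecular Nozaki–Hiyama–Kishi addition of the alkenylchromium species to the C13 ketone. This is a two-electron pathway without a ketyl, so the C12 oxygen is not at risk, and the same tether geometry fixes C13.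

Second, step 7: oxygen transfer may be poorly face-selective, or deprotonation may occur in part on the C14 side, which would give mixtures that the inversion in step 8 cannot correct. The fallback sets out from 8 and comes back at 12, so that steps 8 and 9 fall away. D-Proline-catalysed α-aminoxylation with nitrosobenzene (DMSO, rt) forms the enamine only toward C12 and lets the catalyst, not the substrate, choose the face. D-Proline is chosen by analogy with the sense of induction known for cyclohexanone, and should give the (12S)-12-anilinooxy ketone F3. Cleavage of the N–O bond with catalytic CuSO4 in methanol at 0 °C then gives 12.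

Third, step 8: the activated carbinol may eliminate toward C11, or lose its configuration through enolisation of the oxyphosphonium salt, instead of undergoing clean displacement from the hindered face syn to C10. The fallback sets out from 10 and comes back at 12. Tf2O and pyridine in CH2Cl2 at −20 °C convert 10 into the (12R)-12-triflate F4. Tetrabutylammonium nitrite in DMF displaces the triflate with inversion to the (12S)-12-nitrite ester F5, which is hydrolysed on aqueous work-up to 12.

**Further compounds**

F1 | step 11 | (Z)-2-iodoalkenylborane from iodoboration of 13 (9-borabicyclo[3.3.1]nonan-9-yl on C17, iodine on C16) | I/C(=C\B1C2CCCC1CCC2)C[C@]34CC(=O)[C@@H](O[Si](C)(C)C(C)(C)C)C[C@H]3[C@@]12C=C[C@H](O[Si](C)(C)C(C)(C)C)[C@@](C)(C(=O)O1)[C@H]2[C@@H]4C(=O)OCOCC[Si](C)(C)C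
F2 | step 11 | (12S)-3,12-bis-O-TBS 8-(2-iodoallyl)-13-oxo seco ketone SEM ester | C=C(I)C[C@]23CC(=O)[C@@H](O[Si](C)(C)C(C)(C)C)C[C@H]2[C@@]12C=C[C@H](O[Si](C)(C)C(C)(C)C)[C@@](C)(C(=O)O1)[C@H]2[C@@H]3C(=O)OCOCC[Si](C)(C)C
F3 | step 7 | (12S)-12-anilinooxy seco ynone | C#CC[C@]23CC(=O)[C@@H](ONc4ccccc4)C[C@H]2[C@@]12C=C[C@H](O[Si](C)(C)C(C)(C)C)[C@@](C)(C(=O)O1)[C@H]2[C@@H]3C(=O)OCOCC[Si](C)(C)C
F4 | step 8 | (12R)-12-trifluoromethanesulfonyloxy seco ynone | C#CC[C@]23CC(=O)[C@H](OS(=O)(=O)C(F)(F)F)C[C@H]2[C@@]12C=C[C@H](O[Si](C)(C)C(C)(C)C)[C@@](C)(C(=O)O1)[C@H]2[C@@H]3C(=O)OCOCC[Si](C)(C)C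
F5 | step 8 | (12S)-12-nitrite ester of the seco ynone | C#CC[C@]23CC(=O)[C@@H](ON=O)C[C@H]2[C@@]12C=C[C@H](O[Si](C)(C)C(C)(C)C)[C@@](C)(C(=O)O1)[C@H]2[C@@H]3C(=O)OCOCC[Si](C)(C)C
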